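## Analysis of the target

The target is a 2,3-dihydrobenzofuran. C2 carries a 4-hydroxyphenyl group, C3 a 2,4-dihydroxybenzoyl group, and C5 (para to the ring oxygen on ring A) a 3-(2,4-dihydroxyphenyl)-3-oxopropyl chain. The only stereocentres are the adjacent C2 and C3, both S, with the aryl and aroyl groups trans. C3 is benzylic and α to a ketone, so it epimerises easily and trans is the thermodynamic arrangement; the centre that needs outside control is therefore C2. C2 is also a para-hydroxybenzylic aryl ether lying β to the C3 ketone, so forcing acid (ionisation towards a quinone methide) or forcing base (retro-oxa-Michael opening) can open the ring and erase both centres. Five free phenols and two enolisable aryl ketones add to the sensitivity. The difficulty is to fix C2 absolutely and then to build two 2,4-dihydroxyaryl ketones without putting the heterocycle under harsh conditions. The plan rests on reading O1, C2 with its aryl group, C3, and C3a/C7a of ring A as a flavanone in disguise: the carbonyl carbon on C3 is C4 of a 2-arylchroman-4-one, and the C3–C3a bond is what results when the ring A carbon C4a moves from C4 to C3. An enantiopure flavanone already holds the aryl-bearing stereocentre next to the ring oxygen, so a ring contraction converts it into the trans dihydrobenzofuran ester.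

## Retrosynthetic reasoning

**20 from 19.** The four resorcinol-type hydroxyl groups are masked as methoxymethyl ethers in 19 and released last. These acetals survive hydroxide, Grignard, organolithium and palladium chemistry, and their removal is the only acidic step after the core is built.

**19 from 13 and 18.** The aryl–carbonyl bond of the C3 ketone is cut, giving thioester 13 and boronic acid 18. This bond is chosen because the ring contraction leaves the C3 carbon at the acid oxidation level. A neutral, base-free thioester/boronic acid coupling is the one ketone synthesis that does not need a strong nucleophile, a strong base or a strong Lewis acid next to the acidic C3–H. Boronic acid 18 comes from bromide 15 by halogen–metal exchange and borylation, and 15 from the bromodiol 14.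

**13 from 12 from 11.** These are functional group changes only: thioester from acid, acid from methyl ester. The hydrolysis that gives 12 also removes the pivalate, which is no longer needed once the rearrangement is done.

**11 from 7 and 10.** The aryl–CH2 bond at C5 is cut. A Heck reaction of bromide 7 with vinyl carbinol 10 delivers the saturated aryl ketone directly, without a separate reduction or oxidation. The bromine is the only extra substituent ring A has to carry through the key step, and it is inert there. Carbinol 10 comes from aldehyde 9 by vinyl addition, and 9 from dihydroxy aldehyde 8.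

**7 from 4.** This is the key disconnection. The C3–C3a bond is broken and C3a is reconnected to the ester carbon, which returns the six-membered ketone 4. Forward, an oxidative 1,2-shift of the ring A carbon contracts the pyranone to the dihydrofuran. It forms the C3 stereocentre under control of C2 and leaves the old carbonyl carbon as a methyl ester.

**4 from 3 from 1 and 2.** The C2–aryl bond is cut. A catalytic asymmetric conjugate addition of boronic acid 2 to chromone 1 sets C2 in one step; acylation of phenol 3 then gives 4. The key-step precursor is reached in two steps.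

## Alternatives that were turned down

**Alternative 1: double acylation of a diacid.** Both aryl–carbonyl bonds are cut at once, leading back to the dihydrobenzofuran diacid A1 and two molecules of resorcinol A2. Forward, BF3·OEt2 would make each acid group acylate C4 of A2 and give the 4-O-pivalate of the target, A3.
- For: two ketones form in one step, A2 needs no protection, the regiochemistry on A2 is the classical one, and boron chelation protects the product ketones. On step economy in the endgame this is clearly stronger than the chosen route.
- Against: the two acids differ greatly. The chain acid is unhindered; the C3 acid is secondary, flanked by ring A and the C2 aryl group. Forcing the second acylation needs hot Lewis acid, which can ionise the benzylic C2–O1 bond; A2 is an excellent trap for such a cation. Ketene formation or decarbonylation at C3 and Fries chemistry of the pivalate are further risks.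
- Comparison: A1 would still have to be made enantiopure, most plausibly by the same ring contraction. The chosen route gives up the brevity and instead forms each ketone under neutral palladium catalysis, where C2 is not at risk.

**Alternative 2: biomimetic oxa-addition.** The O1–C2 bond is cut, giving the ring-opened α-aryl chalcone A4. Forward, the chiral phosphoric acid 3,3'-bis(2,4,6-triisopropylphenyl)-1,1'-binaphthyl-2,2'-diyl hydrogen phosphate, of the enantiomeric series that gives (2S,3S)-A5, would tautomerise A4 to its para-quinone methide enol and direct the ring A phenol onto the methide carbon (5-exo-trig). The product is the tetrakis(methoxymethyl) ether A5, which is the same compound as 19.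
- For: it is the most convergent plan, starts from an achiral precursor, and makes the ring and both centres in one step. On convergence and step count it beats the chosen route.
- Against: the enantio-determining step is C–O bond formation at a remote methide carbon in an ion pair with several possible hydrogen-bonding arrangements and two enol geometries. The closure is reversible under the same acid, so any selectivity can drain towards the racemate. The catalyst acid also meets four acid-labile acetals.
- Comparison: the chosen route splits the problem. C2 comes from a catalytic asymmetric C–C bond formation of an established type, checked on a simple flavanone, and C3 from a stereospecific shift.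

**Alternative 3: auxiliary aldol, then aryl ether closure.** The O1–C7a bond is cut, giving the syn aldol N-methoxy-N-methyl amide A6, whose two centres would come from an oxazolidinone-controlled aldol reaction. Forward, Pd(OAc)2 with 2-(di-tert-butylphosphino)-1,1'-binaphthyl and Cs2CO3 would couple the C2 hydroxyl group with the ortho C–Br carbon to give the chloro dihydrobenzofuran amide A7.
- For: the absolute and relative configuration come from very predictable auxiliary chemistry, and the amide of A7 could be turned into the C3 ketone directly with an aryl metal reagent. On certainty of configuration and on the ketone step it is as strong as or stronger than the chosen route.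
- Against: A6 is a β-hydroxy amide with a doubly activated α-hydrogen. Under carbonate at elevated temperature, retro-aldol cleavage, dehydration to the α-aryl cinnamamide and α-epimerisation all compete. The palladium alkoxide of a secondary benzylic alcohol can undergo β-hydride elimination to the ketone. The chain would then have to be attached through an aryl chloride, and the auxiliary is stoichiometric.
- Comparison: the chosen route reaches the core in three steps with catalytic asymmetry and never exposes an aldol-type intermediate to base.

Key step: step 3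

## Assumptions

- The target is taken as the (2S,3S)-trans isomer encoded by its SMILES.
- The sense of induction in step 1 is assigned by analogy with arylation of 3-substituted cyclohexenones, where the (S)-ligand attacks the enone face that corresponds to the (R)-flavanone. The (R)-ligand is therefore specified; if the analogy does not hold, the ligand antipode is used.

## Steps

Step 1
Reactants: 1 6-bromochromone (6-bromo-4H-chromen-4-one); 2 4-hydroxyphenylboronic acid
Product: 3 (S)-6-bromo-2-(4-hydroxyphenyl)chroman-4-one
Conditions: 2 (2 equiv), Pd(OCOCF3)2 (5 mol%), (R)-t-BuPyOx [(R)-4-tert-butyl-2-(pyridin-2-yl)-4,5-dihydrooxazole, 6 mol%], NH4PF6 (30 mol%), H2O (5 equiv), ClCH2CH2Cl, 60 °C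
Reagents that add atoms: none
Why: Asymmetric conjugate addition of an arylboronic acid under cationic divalent palladium–pyridinooxazoline catalysis: transmetalation, enantio-determining insertion of the chromone C2=C3 bond into the aryl–palladium bond, and protonolysis of the palladium enolate by water, with no zerovalent palladium in the cycle, so the C–Br bond should remain. The tert-butyl group of the ligand shields one face of the bound chromone and sets C2 as S; the medium is base-free, so the flavanone is not opened to the chalcone.

Step 2
Reactants: 3 (S)-6-bromo-2-(4-hydroxyphenyl)chroman-4-one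
Product: 4 (S)-6-bromo-2-[4-(pivaloyloxy)phenyl]chroman-4-one
Conditions: t-BuCOCl, pyridine, DMAP (cat.), CH2Cl2, 0 °C → rt
Reagents that add atoms: pivaloyl chloride, CC(C)(C)C(=O)Cl
Why: O-Acylation of the phenol through the N-acylpyridinium salt; pyridine is too weak a base to open the flavanone by retro-oxa-Michael reaction, so C2 is untouched. The pivalate is chosen because it makes ring B electron-poor and resists acid methanolysis in step 3.

Step 3
Reactants: 4 (S)-6-bromo-2-[4-(pivaloyloxy)phenyl]chroman-4-one
Product: 7 methyl (2S,3S)-5-bromo-2-[4-(pivaloyloxy)phenyl]-2,3-dihydrobenzofuran-3-carboxylate, via methyl enol ether 5 (not isolated), via trans C3 iodane 6 (not isolated)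
Conditions: PhI(OAc)2 (1.2 equiv), conc. H2SO4 (1 equiv), HC(OMe)3, 0 °C → rt; aq. NaHCO3
Reagents that add atoms: trimethyl orthoformate, COC(OC)OC (methoxy group of the ester); water, O (carbonyl oxygen, on hydrolysis of the ortho ester at work-up)
Why: Acid and orthoformate convert the ketone into its dimethyl ketal and the methyl enol ether 5; electrophilic trivalent iodine attacks C3 of 5 on the face opposite the pseudo-equatorial C2 aryl group and methanol re-forms the ketal, giving the trans iodane 6 with an equatorial C–I bond. That bond is antiperiplanar to the ring bond C4–C4a, so the ring A carbon C4a migrates from C4 to C3 through a bridged phenonium-type transition state while iodobenzene leaves, and C4 is left as a dimethoxycarbenium ion that is captured by methanol and hydrolysed to the methyl ester on work-up. The closest known reaction type is the oxidative 1,2-aryl rearrangement of aryl ketone ketals with trivalent iodine or Tl(NO3)3, whose ring-contracting form is established for flavanones. The five-membered ring is not closed by a cyclisation but by ring contraction: the C3–C3a bond forms as an intramolecular backside displacement at C3 by the ipso carbon (3-exo-tet through the spiro phenonium), and C4 becomes exocyclic. C3 is the new stereocentre and is set by substrate control from C2: anti delivery of iodine followed by inversion in the shift gives the 2,3-trans ester, and the enolisable C3–H lets any cis ester equilibrate to trans. The step needs ring A to migrate in preference to ring B moving from C2 (isoflavone skeleton) and to loss of the C2 hydrogen (flavone); the ortho ring oxygen on the migrating carbon and the two methoxy groups on C4 favour the ring A shift, and the electron-poor pivaloyloxyphenyl ring disfavours the ring B shift. C2 must also not racemise by acid ring-opening to the 2'-hydroxychalcone; the acyloxy group makes C2 a poor benzylic cation, and the hindered pivalate should survive the acidic methanol.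

Step 4
Reactants: 8 2,4-dihydroxybenzaldehyde
Product: 9 2,4-bis(methoxymethoxy)benzaldehyde
Conditions: MeOCH2Cl (3 equiv), i-Pr2NEt (4 equiv), CH2Cl2, 0 °C → reflux
Reagents that add atoms: chloromethyl methyl ether, COCCl
Why: Double O-alkylation of the phenols to methoxymethyl acetals with a hindered amine base; excess reagent and warming are needed for the hydrogen-bonded ortho hydroxyl group.

Step 5
Reactants: 9 2,4-bis(methoxymethoxy)benzaldehyde
Product: 10 rac-1-[2,4-bis(methoxymethoxy)phenyl]prop-2-en-1-ol
Conditions: CH2=CHMgBr, THF, −78 → 0 °C; aq. NH4Cl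
Reagents that add atoms: vinylmagnesium bromide, C=C[Mg]Br
Why: 1,2-Addition of a vinyl Grignard reagent to the aldehyde; the carbinol centre forms as a racemate, which does not matter because it becomes the ketone carbon in step 6.

Step 6
Reactants: 7 methyl (2S,3S)-5-bromo-2-[4-(pivaloyloxy)phenyl]-2,3-dihydrobenzofuran-3-carboxylate; 10 rac-1-[2,4-bis(methoxymethoxy)phenyl]prop-2-en-1-ol
Product: 11 methyl (2S,3S)-5-{3-[2,4-bis(methoxymethoxy)phenyl]-3-oxopropyl}-2-[4-(pivaloyloxy)phenyl]-2,3-dihydrobenzofuran-3-carboxylate
Conditions: 10 (1.5 equiv), Pd(OAc)2 (5 mol%), P(o-tol)3 (10 mol%), n-Bu4NCl, NaHCO3, DMF, 100 °C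
Reagents that add atoms: none
Why: Mizoroki–Heck arylation of an allylic alcohol: syn insertion puts the aryl group on the terminal carbon, β-hydride elimination towards the carbinol carbon gives the enol, and tautomerisation gives the saturated aryl ketone, so the chain arrives at the right oxidation level in one step. Hydrogencarbonate is too weak to cleave the pivalate or open the ring, and C3 can at most equilibrate towards the trans ester it already is.

Step 7
Reactants: 11 methyl (2S,3S)-5-{3-[2,4-bis(methoxymethoxy)phenyl]-3-oxopropyl}-2-[4-(pivaloyloxy)phenyl]-2,3-dihydrobenzofuran-3-carboxylate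
Product: 12 (2S,3S)-5-{3-[2,4-bis(methoxymethoxy)phenyl]-3-oxopropyl}-2-(4-hydroxyphenyl)-2,3-dihydrobenzofuran-3-carboxylic acid
Conditions: LiOH·H2O (5 equiv), THF/MeOH/H2O, 0 °C → rt; then 1 M HCl to pH 4 at 0 °C
Reagents that add atoms: lithium hydroxide, [Li+].[OH-] (the hydroxide oxygen becomes an oxygen of the carboxylic acid)
Why: Saponification of the methyl ester and, deliberately in the same operation, of the aryl pivalate, whose task ended with step 3; the acetals and the chain ketone are stable to hydroxide. The π system of a C3 enolate lies perpendicular to the C2–O1 bond in the five-membered ring, so base can only epimerise C3 towards trans, and β-elimination of the phenoxide is stereoelectronically poor.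

Step 8
Reactants: 12 (2S,3S)-5-{3-[2,4-bis(methoxymethoxy)phenyl]-3-oxopropyl}-2-(4-hydroxyphenyl)-2,3-dihydrobenzofuran-3-carboxylic acid
Product: 13 S-(4-methylphenyl) (2S,3S)-5-{3-[2,4-bis(methoxymethoxy)phenyl]-3-oxopropyl}-2-(4-hydroxyphenyl)-2,3-dihydrobenzofuran-3-carbothioate
Conditions: 4-MeC6H4SH (3 equiv), EDC·HCl (1.3 equiv), DMAP (5 mol%), CH2Cl2, 0 °C → rt
Reagents that add atoms: 4-methylbenzenethiol, Cc1ccc(S)cc1
Why: Carbodiimide-mediated (Steglich-type) thioesterification; the thiol, used in excess, is far more nucleophilic towards the O-acylisourea than the free phenol, so S-acylation should outrun O-acylation and oligomerisation.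

Step 9
Reactants: 14 4-bromoresorcinol (4-bromobenzene-1,3-diol)
Product: 15 1-bromo-2,4-bis(methoxymethoxy)benzene
Conditions: MeOCH2Cl (3 equiv), i-Pr2NEt (4 equiv), CH2Cl2, 0 °C → rt
Reagents that add atoms: chloromethyl methyl ether, COCCl
Why: O-Alkylation of both phenols to methoxymethyl ethers with amine base; the aryl bromide is inert.

Step 10
Reactants: 15 1-bromo-2,4-bis(methoxymethoxy)benzene
Product: 18 2,4-bis(methoxymethoxy)phenylboronic acid, via aryllithium 16 (not isolated), via lithium aryltriisopropoxyborate 17 (not isolated)
Conditions: n-BuLi, THF, −78 °C; B(Oi-Pr)3, −78 °C → rt; aq. NH4Cl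
Reagents that add atoms: triisopropyl borate, CC(C)OB(OC(C)C)OC(C)C; water, O (hydroxyl groups on boron)
Why: Bromine–lithium exchange at low temperature (the ortho acetal oxygen chelates lithium), capture by the borate to the ate complex, and mild hydrolysis to the boronic acid. The bromide fixes the regiochemistry, which a directed lithiation of the parent bis-ether would not.

Step 11
Reactants: 13 S-(4-methylphenyl) (2S,3S)-5-{3-[2,4-bis(methoxymethoxy)phenyl]-3-oxopropyl}-2-(4-hydroxyphenyl)-2,3-dihydrobenzofuran-3-carbothioate; 18 2,4-bis(methoxymethoxy)phenylboronic acid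
Product: 19 1-[2,4-bis(methoxymethoxy)phenyl]-3-{(2S,3S)-3-[2,4-bis(methoxymethoxy)benzoyl]-2-(4-hydroxyphenyl)-2,3-dihydrobenzofuran-5-yl}propan-1-one
Conditions: 18 (2 equiv), Pd2(dba)3 (5 mol%), P(2-furyl)3 (20 mol%), Cu(O2C-2-C4H3S) (univalent copper thiophene-2-carboxylate, 1.6 equiv), THF, 50 °C, argon
Reagents that add atoms: none
Why: Liebeskind–Srogl ketone synthesis: zerovalent palladium inserts into the C–S bond, the univalent copper carboxylate binds sulfur and activates boron for base-free transmetalation, and reductive elimination gives the aryl ketone. The medium is neutral, so the acidic C3–H, the free phenol, the chain ketone and the acetals are tolerated and C3 stays trans.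

Step 12
Reactants: 19 1-[2,4-bis(methoxymethoxy)phenyl]-3-{(2S,3S)-3-[2,4-bis(methoxymethoxy)benzoyl]-2-(4-hydroxyphenyl)-2,3-dihydrobenzofuran-5-yl}propan-1-one
Product: 20 1-(2,4-dihydroxyphenyl)-3-[(2S,3S)-3-(2,4-dihydroxybenzoyl)-2-(4-hydroxyphenyl)-2,3-dihydrobenzofuran-5-yl]propan-1-one (the target)
Conditions: 3 M aq. HCl, MeOH/THF, 40 °C
Reagents that add atoms: none
Why: Acid-catalysed transacetalisation of the four methoxymethyl ethers to the solvent methanol. At this acidity and temperature the C2–O1 bond should hold, because the acyl-bearing C3 destabilises a cation at C2 and an enol at C3 cannot expel O1 for stereoelectronic reasons; C3 remains the thermodynamic trans epimer.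

## Compound list

1 | 6-bromochromone (6-bromo-4H-chromen-4-one) | O=c1ccoc2ccc(Br)cc12 | starting material
2 | 4-hydroxyphenylboronic acid | OB(O)c1ccc(O)cc1 | starting material
3 | (S)-6-bromo-2-(4-hydroxyphenyl)chroman-4-one | O=C1C[C@@H](c2ccc(O)cc2)Oc2ccc(Br)cc21 | intermediate
4 | (S)-6-bromo-2-[4-(pivaloyloxy)phenyl]chroman-4-one | O=C1C[C@@H](c2ccc(OC(=O)C(C)(C)C)cc2)Oc2ccc(Br)cc21 | intermediate
5 | (S)-6-bromo-4-methoxy-2-[4-(pivaloyloxy)phenyl]-2H-chromene (methyl enol ether, formed in the flask) | COC1=C[C@@H](c2ccc(OC(=O)C(C)(C)C)cc2)Oc2ccc(Br)cc21 | intermediate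
6 | acetoxy{(2R,3R)-6-bromo-4,4-dimethoxy-2-[4-(pivaloyloxy)phenyl]chroman-3-yl}(phenyl)-λ3-iodane (2,3-trans, formed in the flask; C2 has the same geometry as in 4, its descriptor changes only because iodine raises the priority of C3) | COC1(OC)[C@H](I(OC(C)=O)c2ccccc2)[C@@H](c2ccc(OC(=O)C(C)(C)C)cc2)Oc2ccc(Br)cc21 | intermediate
7 | methyl (2S,3S)-5-bromo-2-[4-(pivaloyloxy)phenyl]-2,3-dihydrobenzofuran-3-carboxylate | Brc1ccc2c(c1)[C@H](C(=O)OC)[C@@H](c1ccc(OC(=O)C(C)(C)C)cc1)O2 | intermediate
8 | 2,4-dihydroxybenzaldehyde | O=Cc1ccc(O)cc1O | starting material
9 | 2,4-bis(methoxymethoxy)benzaldehyde | O=Cc1ccc(OCOC)cc1OCOC | intermediate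
10 | rac-1-[2,4-bis(methoxymethoxy)phenyl]prop-2-en-1-ol | C=CC(O)c1ccc(OCOC)cc1OCOC | intermediate
11 | methyl (2S,3S)-5-{3-[2,4-bis(methoxymethoxy)phenyl]-3-oxopropyl}-2-[4-(pivaloyloxy)phenyl]-2,3-dihydrobenzofuran-3-carboxylate | O=C(CCc1ccc2c(c1)[C@H](C(=O)OC)[C@@H](c1ccc(OC(=O)C(C)(C)C)cc1)O2)c1ccc(OCOC)cc1OCOC | intermediate
12 | (2S,3S)-5-{3-[2,4-bis(methoxymethoxy)phenyl]-3-oxopropyl}-2-(4-hydroxyphenyl)-2,3-dihydrobenzofuran-3-carboxylic acid | O=C(CCc1ccc2c(c1)[C@H](C(=O)O)[C@@H](c1ccc(O)cc1)O2)c1ccc(OCOC)cc1OCOC | intermediate
13 | S-(4-methylphenyl) (2S,3S)-5-{3-[2,4-bis(methoxymethoxy)phenyl]-3-oxopropyl}-2-(4-hydroxyphenyl)-2,3-dihydrobenzofuran-3-carbothioate | O=C(CCc1ccc2c(c1)[C@H](C(=O)Sc1ccc(C)cc1)[C@@H](c1ccc(O)cc1)O2)c1ccc(OCOC)cc1OCOC | intermediate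
14 | 4-bromoresorcinol (4-bromobenzene-1,3-diol) | Oc1ccc(Br)c(O)c1 | starting material
15 | 1-bromo-2,4-bis(methoxymethoxy)benzene | COCOc1ccc(Br)c(OCOC)c1 | intermediate
16 | [2,4-bis(methoxymethoxy)phenyl]lithium (formed in the flask) | [Li]c1ccc(OCOC)cc1OCOC | intermediate
17 | lithium [2,4-bis(methoxymethoxy)phenyl]tri(propan-2-yloxy)borate (formed in the flask) | [Li+].CC(C)O[B-](OC(C)C)(OC(C)C)c1ccc(OCOC)cc1OCOC | intermediate
18 | 2,4-bis(methoxymethoxy)phenylboronic acid | OB(O)c1ccc(OCOC)cc1OCOC | intermediate
19 | 1-[2,4-bis(methoxymethoxy)phenyl]-3-{(2S,3S)-3-[2,4-bis(methoxymethoxy)benzoyl]-2-(4-hydroxyphenyl)-2,3-dihydrobenzofuran-5-yl}propan-1-one | O=C(CCc1ccc2c(c1)[C@H](C(=O)c1ccc(OCOC)cc1OCOC)[C@@H](c1ccc(O)cc1)O2)c1ccc(OCOC)cc1OCOC | intermediate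
20 | 1-(2,4-dihydroxyphenyl)-3-[(2S,3S)-3-(2,4-dihydroxybenzoyl)-2-(4-hydroxyphenyl)-2,3-dihydrobenzofuran-5-yl]propan-1-one | O=C(CCc1ccc2c(c1)[C@H](C(=O)c1ccc(O)cc1O)[C@@H](c1ccc(O)cc1)O2)c1ccc(O)cc1O | target

## Step count and risks

Total step count: 12. Longest linear sequence: 8 steps (steps 1, 2, 3, 6, 7, 8, 11, 12, from 1).

**Step 3 (key step).** The most likely failures are a competing shift of ring B from C2 to C3 (isoflavone skeleton), loss of the C2 hydrogen to the flavone, and partial racemisation of C2 by acid ring-opening. The bromine, meta to the migrating carbon, slows the ring A shift inductively and gives these side paths more time.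

**Step 1.** Protodeboronation of the electron-rich boronic acid and binding of the free phenol to the cationic palladium may stall the reaction, and the face selectivity may be insufficient or of the unexpected sense. Fallback, from 2 and 1 back to 4: acylate 2 first with pivaloyl chloride and pyridine to 4-(pivaloyloxy)phenylboronic acid F1. Add F1 to 1 in a rhodium-catalysed asymmetric 1,4-addition ([Rh(OH)(cod)]2, univalent rhodium, with an electron-poor atropisomeric bisphosphine, in aqueous toluene). This gives 4 directly and avoids handling the base-sensitive hydroxyflavanone 3.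

**Step 6.** Oxidative addition into the electron-rich aryl bromide may be slow at a temperature where the doubly activated benzylic allylic alcohol ionises, or is isomerised by palladium hydride to the saturated ketone before it couples. β-Hydride elimination away from the carbinol would give the arylated allylic alcohol. Fallback, from 10 and 7 back to 11: oxidise 10 with MnO2 to the vinyl ketone 1-[2,4-bis(methoxymethoxy)phenyl]prop-2-en-1-one F2, used at once. A Heck reaction of F2 with 7 gives the chalcone methyl (2S,3S)-5-{(E)-3-[2,4-bis(methoxymethoxy)phenyl]-3-oxoprop-1-en-1-yl}-2-[4-(pivaloyloxy)phenyl]-2,3-dihydrobenzofuran-3-carboxylate F3. Conjugate reduction with [CuH(PPh3)]6 then saturates only the enone double bond and gives 11.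

**Step 11.** Transmetalation of the ortho-substituted, electron-rich boronic acid onto a hindered secondary acylpalladium may be slower than copper-mediated protodeboronation, and the acylpalladium may lose carbon monoxide. Fallback, from 15 and 13 back to 19: convert 15 by bromine–lithium exchange (via 16) and ZnCl2 into [2,4-bis(methoxymethoxy)phenyl]zinc chloride F4. Couple F4 (excess, since one equivalent is consumed by the phenol) with 13 using PdCl2(PPh3)2 in THF/toluene at room temperature (Fukuyama coupling) to give 19.

**Step 12.** The free para-hydroxyl group on the C2 aryl ring can assist acid ionisation of the C2–O1 bond, which would cause ring-opening or loss of configuration at C2. The para acetals may also cleave slowly and call for harsher acid. Fallback, from 19 back to 20: re-acylate the single free phenol of 19 with pivaloyl chloride and pyridine to 1-[2,4-bis(methoxymethoxy)phenyl]-3-{(2S,3S)-3-[2,4-bis(methoxymethoxy)benzoyl]-2-[4-(pivaloyloxy)phenyl]-2,3-dihydrobenzofuran-5-yl}propan-1-one F5. Remove the four acetals with HCl in methanol while the C2 aryl ring is deactivated, giving 1-(2,4-dihydroxyphenyl)-3-{(2S,3S)-3-(2,4-dihydroxybenzoyl)-2-[4-(pivaloyloxy)phenyl]-2,3-dihydrobenzofuran-5-yl}propan-1-one F6. Cleave the pivalate last with K2CO3 in methanol at 0 °C to give 20.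

## Further compounds

F1 | step 1 | 4-(pivaloyloxy)phenylboronic acid | CC(C)(C)C(=O)Oc1ccc(B(O)O)cc1
F2 | step 6 | 1-[2,4-bis(methoxymethoxy)phenyl]prop-2-en-1-one | C=CC(=O)c1ccc(OCOC)cc1OCOC
F3 | step 6 | methyl (2S,3S)-5-{(E)-3-[2,4-bis(methoxymethoxy)phenyl]-3-oxoprop-1-en-1-yl}-2-[4-(pivaloyloxy)phenyl]-2,3-dihydrobenzofuran-3-carboxylate | O=C(/C=C/c1ccc2c(c1)[C@H](C(=O)OC)[C@@H](c1ccc(OC(=O)C(C)(C)C)cc1)O2)c1ccc(OCOC)cc1OCOC
F4 | step 11 | [2,4-bis(methoxymethoxy)phenyl]zinc chloride | Cl[Zn]c1ccc(OCOC)cc1OCOC
F5 | step 12 | 1-[2,4-bis(methoxymethoxy)phenyl]-3-{(2S,3S)-3-[2,4-bis(methoxymethoxy)benzoyl]-2-[4-(pivaloyloxy)phenyl]-2,3-dihydrobenzofuran-5-yl}propan-1-one | O=C(CCc1ccc2c(c1)[C@H](C(=O)c1ccc(OCOC)cc1OCOC)[C@@H](c1ccc(OC(=O)C(C)(C)C)cc1)O2)c1ccc(OCOC)cc1OCOC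
F6 | step 12 | 1-(2,4-dihydroxyphenyl)-3-{(2S,3S)-3-(2,4-dihydroxybenzoyl)-2-[4-(pivaloyloxy)phenyl]-2,3-dihydrobenzofuran-5-yl}propan-1-one | O=C(CCc1ccc2c(c1)[C@H](C(=O)c1ccc(O)cc1O)[C@@H](c1ccc(OC(=O)C(C)(C)C)cc1)O2)c1ccc(O)cc1O
A1 | alternative 1 | (2S,3S)-5-(2-carboxyethyl)-2-[4-(pivaloyloxy)phenyl]-2,3-dihydrobenzofuran-3-carboxylic acid | OC(=O)CCc1ccc2c(c1)[C@H](C(=O)O)[C@@H](c1ccc(OC(=O)C(C)(C)C)cc1)O2
A2 | alternative 1 | resorcinol (benzene-1,3-diol) | Oc1cccc(O)c1
A3 | alternative 1 | 1-(2,4-dihydroxyphenyl)-3-{(2S,3S)-3-(2,4-dihydroxybenzoyl)-2-[4-(pivaloyloxy)phenyl]-2,3-dihydrobenzofuran-5-yl}propan-1-one (identical with F6) | O=C(CCc1ccc2c(c1)[C@H](C(=O)c1ccc(O)cc1O)[C@@H](c1ccc(OC(=O)C(C)(C)C)cc1)O2)c1ccc(O)cc1O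
A4 | alternative 2 | 2-{5-[3-(2,4-bis(methoxymethoxy)phenyl)-3-oxopropyl]-2-hydroxyphenyl}-1-[2,4-bis(methoxymethoxy)phenyl]-3-(4-hydroxyphenyl)prop-2-en-1-one | O=C(CCc1ccc(O)c(c1)C(=Cc1ccc(O)cc1)C(=O)c1ccc(OCOC)cc1OCOC)c1ccc(OCOC)cc1OCOC
A5 | alternative 2 | 1-[2,4-bis(methoxymethoxy)phenyl]-3-{(2S,3S)-3-[2,4-bis(methoxymethoxy)benzoyl]-2-(4-hydroxyphenyl)-2,3-dihydrobenzofuran-5-yl}propan-1-one (identical with 19) | O=C(CCc1ccc2c(c1)[C@H](C(=O)c1ccc(OCOC)cc1OCOC)[C@@H](c1ccc(O)cc1)O2)c1ccc(OCOC)cc1OCOC
A6 | alternative 3 | (2S,3S)-2-(2-bromo-5-chlorophenyl)-3-hydroxy-N-methoxy-N-methyl-3-[4-(methoxymethoxy)phenyl]propanamide (syn aldol) | Clc1ccc(Br)c(c1)[C@H](C(=O)N(C)OC)[C@@H](c1ccc(OCOC)cc1)O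
A7 | alternative 3 | (2S,3S)-5-chloro-N-methoxy-N-methyl-2-[4-(methoxymethoxy)phenyl]-2,3-dihydrobenzofuran-3-carboxamide | Clc1ccc2c(c1)[C@H](C(=O)N(C)OC)[C@@H](c1ccc(OCOC)cc1)O2
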